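**Plan**

- Unit 1 is the catechol flavanone (rings A, B, C) and unit 2 the naringenin part (rings D, E, F). In unit 1, C2 is a CH flanked by O1 and the electron-rich ring B, so it can be carried as an O1–CH2–ring B ether whose hydridic C–H is open to a carbene on C3, the carbon between the C4 ketone and ring D.
- Retrosynthesis: C2–C3 of unit 1 (ring C) is cut to an α-diazo ketone; N2 is taken off C3 to give a deoxybenzoin; C4–C4a is cut to a ring A arylzinc and the unit 2 C8-acetic acid; the C8–CH2 bond of unit 2 goes back to a 7-O-allyl ether of (2S)-naringenin; the ring A bromide goes back to 3,5-bis(benzyloxy)phenol and the ring B benzyl chloride.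
- Forward: rings D, E, F come intact from naringenin and gain a two-carbon arm at C8 (Claisen, oxidative cleavage). Ring A is brominated next to its free hydroxyl group, takes the ring B benzyl group on that oxygen, and is joined by Negishi acylation; diazo transfer follows and ring C closes last.
- Stereochemistry: C2 of unit 2 (S) comes from the chiral pool and is shielded by keeping strong external base away from the flavanone. C2 and C3 of unit 1 (R,R, cis) are created together in the dirhodium step under catalyst control and see no base afterwards.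
- Protecting groups: O1 carries the 3,4-bis(benzyloxy)benzyl group (ring B plus C2). O5 and O7 of unit 1 carry plain benzyl groups, whose C–H bonds are less hydridic, and O7 of unit 2 a silyl ether. Six benzyl ethers leave in the final hydrogenolysis.

Key step: step 11

Assumption 1: (2S)-naringenin, 3,5-bis(benzyloxy)phenol and 3,4-bis(benzyloxy)benzyl chloride are bought; the chloride is otherwise a reduction and a chlorination away from 3,4-bis(benzyloxy)benzaldehyde.
Assumption 2: Rh2(S-PTTL)4 is taken to give the (2R,3R) sense in the insertion; if the first run shows (2S,3S), the mirror-image catalyst Rh2(R-PTTL)4 is used instead.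

**Route**

Step 1
Reactants: 1 (2S)-naringenin
Product: 2 (2S)-7-O-allylnaringenin
Conditions: allyl alcohol (1.05 equiv), PPh3, DIAD, THF, 0 °C → rt
Reagents that add atoms: allyl alcohol, C=CCO
Why: Mitsunobu etherification alkylates the most acidic phenol (7-OH, para to the C4 carbonyl) first and uses no external base, so ring F should not open to the chalcone and C2 should stay S.

Step 2
Reactants: 2 (2S)-7-O-allylnaringenin
Product: 3 (2S)-7-O-allyl-4',5-di-O-benzylnaringenin
Conditions: BnOH (2.5 equiv), PPh3, DIAD, THF, 0 → 40 °C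
Reagents that add atoms: benzyl alcohol, OCc1ccccc1
Why: A second Mitsunobu etherification benzylates the ring E phenol and, more slowly, the hydrogen-bonded 5-OH (Mitsunobu alkylation of chelated 5-hydroxy groups of flavanones is known), again without base at C2.

Step 3
Reactants: 3 (2S)-7-O-allyl-4',5-di-O-benzylnaringenin
Product: 4 (2S)-8-allyl-4',5-di-O-benzylnaringenin
Conditions: 1,2-dichlorobenzene, 180 °C, sealed tube, argon
Reagents that add atoms: none
Why: The aromatic Claisen rearrangement ([3,3] shift, then tautomerisation) moves the allyl group from O7 to an ortho carbon, expected mainly at C8 between O7 and the ring oxygen O1; the neutral medium should leave C2 untouched and any 6-allyl isomer is removed by chromatography.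

Step 4
Reactants: 4 (2S)-8-allyl-4',5-di-O-benzylnaringenin
Product: 5 (2S)-8-allyl-4',5-di-O-benzyl-7-O-triisopropylsilylnaringenin
Conditions: TIPSCl, imidazole, DMF, rt → 40 °C
Reagents that add atoms: chlorotriisopropylsilane, CC(C)[Si](Cl)(C(C)C)C(C)C
Why: Standard phenol silylation; a silyl ether is chosen for O7 because, unlike a benzyl ether, it offers the later carbene no activated C–H for a five-membered insertion, and the bulky silyl group should withstand the acid chloride and DBU steps.

Step 5
Reactants: 5 (2S)-8-allyl-4',5-di-O-benzyl-7-O-triisopropylsilylnaringenin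
Product: 6 unit 2 C8-acetaldehyde
Conditions: OsO4 (2 mol %), NaIO4, 2,6-lutidine, dioxane/H2O, rt
Reagents that add atoms: osmium tetroxide (catalytic oxygen carrier), O=[Os](=O)(=O)=O; sodium periodate, [Na+].[O-]I(=O)(=O)=O
Why: Lemieux–Johnson oxidation (dihydroxylation, then periodate cleavage) turns the terminal alkene into the arylacetaldehyde and spares the electron-rich arenes that ozone would attack.

Step 6
Reactants: 6 unit 2 C8-acetaldehyde
Product: 7 unit 2 C8-acetic acid
Conditions: NaClO2, NaH2PO4, 2-methyl-2-butene (large excess), t-BuOH/THF/H2O, 0 °C → rt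
Reagents that add atoms: sodium chlorite, [Na+].[O-]Cl=O
Why: Pinnick oxidation takes the aldehyde to the acid under buffered conditions, with the alkene scavenger intercepting hypochlorite before it can chlorinate ring D.

Step 7
Reactants: 8 3,5-bis(benzyloxy)phenol
Product: 9 3,5-bis(benzyloxy)-2-bromophenol
Conditions: NBS (1.0 equiv, slow addition), i-Pr2NH (10 mol %), CH2Cl2, −78 → 0 °C
Reagents that add atoms: N-bromosuccinimide, O=C1CCC(=O)N1Br
Why: Amine-catalysed ortho-selective electrophilic bromination of a phenol, in which the N-bromoamine formed in the flask is delivered through a hydrogen bond to a carbon next to the hydroxyl group (C2 and C6 are equivalent) while C4 is shielded by two benzyloxy groups, so the unsymmetrical monobromide should predominate and is told from the symmetrical 4-bromo isomer by its two inequivalent ring protons.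

Step 8
Reactants: 9 3,5-bis(benzyloxy)-2-bromophenol; 10 3,4-bis(benzyloxy)benzyl chloride
Product: 11 1,5-bis(benzyloxy)-3-[3,4-bis(benzyloxy)benzyloxy]-2-bromobenzene
Conditions: K2CO3 (1.5 equiv), n-Bu4NI (10 mol %), DMF, rt → 50 °C
Reagents that add atoms: none
Why: Williamson etherification of the phenoxide with the benzylic chloride (iodide catalysis) places ring B and the future C2 on the oxygen next to the bromine, which becomes O1.

Step 9
Reactants: 7 unit 2 C8-acetic acid; 11 1,5-bis(benzyloxy)-3-[3,4-bis(benzyloxy)benzyloxy]-2-bromobenzene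
Product: 15 ring A–unit 2 deoxybenzoin, via acyl chloride 12 (not isolated), via aryllithium 13 (not isolated), via arylzinc chloride 14 (not isolated)
Conditions: (a) 7, 1-chloro-N,N,2-trimethylprop-1-en-1-amine, CH2Cl2, 0 °C → rt, evaporate; (b) 11, n-BuLi, THF, −78 °C, then ZnCl2, −78 → 0 °C; (c) add 12, Pd(PPh3)4 (5 mol %), THF, 0 °C → rt
Reagents that add atoms: none
Why: Negishi acylation: bromine–lithium exchange and transmetalation give a non-basic arylzinc that couples with the acid chloride under zerovalent-palladium catalysis without adding to or enolising the flavanone ketone, and the bromine fixes the ketone between the O1 ether and O5.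

Step 10
Reactants: 15 ring A–unit 2 deoxybenzoin
Product: 16 α-diazo deoxybenzoin
Conditions: p-ABSA (1.5 equiv), DBU (1.5 equiv), dry MeCN/THF, 0 °C → rt, dark
Reagents that add atoms: 4-acetamidobenzenesulfonyl azide, CC(=O)Nc1ccc(cc1)S(=O)(=O)N=[N+]=[N-]
Why: Regitz diazo transfer to the methylene flanked by the ketone and ring D, which DBU should deprotonate far more readily than C3 of unit 2, so ring F stays closed.

Step 11
Reactants: 16 α-diazo deoxybenzoin
Product: 17 protected cis-(2R,3R) biflavanone
Conditions: Rh2(S-PTTL)4 [dirhodium tetrakis(N-phthaloyl-(S)-tert-leucinate)] (2 mol %), toluene, 4 Å MS, 0 °C, slow addition of 16 to high dilution; neutral work-up, deactivated silica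
Reagents that add atoms: none
Why: Rh2(S-PTTL)4, dirhodium tetrakis[N-phthaloyl-(S)-tert-leucinate] (a divalent-rhodium carboxylate dimer), expels N2 from 16 to give an aryl/acyl rhodium carbenoid at C3, which inserts through a concerted, hydride-transfer-like three-centre transition state into a benzylic C–H of the ortho O1–CH2–ring B ether and so forms C2–C3. The closest known reaction is the dirhodium-catalysed intramolecular C–H insertion of 2-alkoxyphenyl α-diazo ketones and aryldiazoacetates next to an ether oxygen, which gives cis-2,3-disubstituted chroman-4-ones and dihydrobenzofurans. Ring C (O1, C2, C3, C4, C4a, C8a) closes as a six-membered ring by 1,6-insertion. C2 and C3 are set in the same event: the cis relation should arise because ring B and the orthogonal, doubly ortho-substituted ring D both turn away from the carboxylate wall and no base is present to equilibrate C3, while the chiral phthalimido ligands select which diastereotopic benzylic hydrogen is replaced and thereby the (2R,3R) sense. The step needs this insertion to beat attack of the O1 lone pair (oxonium ylide, then 1,2-benzyl shift), the same 1,6-insertion into the plain benzyl ether on O5, and insertion elsewhere. The para-alkoxy group of ring B makes the target C–H markedly more hydridic than that of the unsubstituted benzyl ether, a difference the selective donor/acceptor carbenoid should read; the hindered carbenoid disfavours ylide formation, O7 of unit 2 is silylated, and C2–H of unit 2 is held out of reach by ring F.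

Step 12
Reactants: 17 protected cis-(2R,3R) biflavanone
Product: 18 desilylated biflavanone
Conditions: HF·pyridine, pyridine, THF, 0 °C → rt
Reagents that add atoms: none
Why: Fluoride cleavage of the aryl silyl ether under buffered, weakly acidic conditions that should not enolise C3 of unit 1 and are too mild to cleave benzyl ethers.

Step 13
Reactants: 18 desilylated biflavanone
Product: 19 target biflavanone
Conditions: H2 (1 atm), Pd(OH)2/C, THF/MeOH, rt; Sephadex LH-20
Reagents that add atoms: none
Why: Catalytic hydrogenolysis removes the six benzyl ethers under neutral conditions that should neither epimerise C3 nor open a pyranone ring.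

**Compound list**

1 | (2S)-naringenin, (2S)-5,7-dihydroxy-2-(4-hydroxyphenyl)chroman-4-one | O=C1C[C@@H](c2ccc(O)cc2)Oc2c1c(O)cc(O)c2 | starting material
2 | (2S)-7-(allyloxy)-5-hydroxy-2-(4-hydroxyphenyl)chroman-4-one | O=C1C[C@@H](c2ccc(O)cc2)Oc2c1c(O)cc(OCC=C)c2 | intermediate
3 | (2S)-7-(allyloxy)-5-(benzyloxy)-2-[4-(benzyloxy)phenyl]chroman-4-one | O=C1C[C@@H](c2ccc(OCc3ccccc3)cc2)Oc2c1c(OCc3ccccc3)cc(OCC=C)c2 | intermediate
4 | (2S)-8-allyl-5-(benzyloxy)-2-[4-(benzyloxy)phenyl]-7-hydroxychroman-4-one | O=C1C[C@@H](c2ccc(OCc3ccccc3)cc2)Oc2c1c(OCc3ccccc3)cc(O)c2CC=C | intermediate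
5 | (2S)-8-allyl-5-(benzyloxy)-2-[4-(benzyloxy)phenyl]-7-(triisopropylsilyloxy)chroman-4-one | O=C1C[C@@H](c2ccc(OCc3ccccc3)cc2)Oc2c1c(OCc3ccccc3)cc(O[Si](C(C)C)(C(C)C)C(C)C)c2CC=C | intermediate
6 | 2-{(2S)-5-(benzyloxy)-2-[4-(benzyloxy)phenyl]-4-oxo-7-(triisopropylsilyloxy)chroman-8-yl}acetaldehyde | O=C1C[C@@H](c2ccc(OCc3ccccc3)cc2)Oc2c1c(OCc3ccccc3)cc(O[Si](C(C)C)(C(C)C)C(C)C)c2CC=O | intermediate
7 | 2-{(2S)-5-(benzyloxy)-2-[4-(benzyloxy)phenyl]-4-oxo-7-(triisopropylsilyloxy)chroman-8-yl}acetic acid | O=C1C[C@@H](c2ccc(OCc3ccccc3)cc2)Oc2c1c(OCc3ccccc3)cc(O[Si](C(C)C)(C(C)C)C(C)C)c2CC(=O)O | intermediate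
8 | 3,5-bis(benzyloxy)phenol | Oc1cc(OCc2ccccc2)cc(OCc2ccccc2)c1 | starting material
9 | 3,5-bis(benzyloxy)-2-bromophenol | Oc1cc(OCc2ccccc2)cc(OCc2ccccc2)c1Br | intermediate
10 | 3,4-bis(benzyloxy)benzyl chloride | ClCc1ccc(OCc2ccccc2)c(OCc2ccccc2)c1 | starting material
11 | 1,5-bis(benzyloxy)-3-[3,4-bis(benzyloxy)benzyloxy]-2-bromobenzene | Brc1c(OCc2ccccc2)cc(OCc2ccccc2)cc1OCc1ccc(OCc2ccccc2)c(OCc2ccccc2)c1 | intermediate
12 | acid chloride of 7 (formed in the flask), 2-{(2S)-5-(benzyloxy)-2-[4-(benzyloxy)phenyl]-4-oxo-7-(triisopropylsilyloxy)chroman-8-yl}acetyl chloride | O=C1C[C@@H](c2ccc(OCc3ccccc3)cc2)Oc2c1c(OCc3ccccc3)cc(O[Si](C(C)C)(C(C)C)C(C)C)c2CC(=O)Cl | intermediate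
13 | {2,4-bis(benzyloxy)-6-[3,4-bis(benzyloxy)benzyloxy]phenyl}lithium (formed in the flask) | [Li]c1c(OCc2ccccc2)cc(OCc2ccccc2)cc1OCc1ccc(OCc2ccccc2)c(OCc2ccccc2)c1 | intermediate
14 | {2,4-bis(benzyloxy)-6-[3,4-bis(benzyloxy)benzyloxy]phenyl}zinc chloride (formed in the flask) | Cl[Zn]c1c(OCc2ccccc2)cc(OCc2ccccc2)cc1OCc1ccc(OCc2ccccc2)c(OCc2ccccc2)c1 | intermediate
15 | deoxybenzoin: (2S)-5-(benzyloxy)-2-[4-(benzyloxy)phenyl]-7-(triisopropylsilyloxy)chroman-4-one bearing at C8 a CH2–C(=O)–aryl group, aryl = 2,4-bis(benzyloxy)-6-[3,4-bis(benzyloxy)benzyloxy]phenyl | O=C1C[C@@H](c2ccc(OCc3ccccc3)cc2)Oc2c1c(OCc3ccccc3)cc(O[Si](C(C)C)(C(C)C)C(C)C)c2CC(=O)c1c(OCc2ccccc2)cc(OCc2ccccc2)cc1OCc1ccc(OCc2ccccc2)c(OCc2ccccc2)c1 | intermediate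
16 | α-diazo ketone: as 15 with C(=N2) in place of the CH2 between ring D and the ketone | O=C1C[C@@H](c2ccc(OCc3ccccc3)cc2)Oc2c1c(OCc3ccccc3)cc(O[Si](C(C)C)(C(C)C)C(C)C)c2C(=[N+]=[N-])C(=O)c1c(OCc2ccccc2)cc(OCc2ccccc2)cc1OCc1ccc(OCc2ccccc2)c(OCc2ccccc2)c1 | intermediate
17 | protected biflavanone: unit 1 = (2R,3R)-cis-5,7-bis(benzyloxy)-2-[3,4-bis(benzyloxy)phenyl]chroman-4-one, bonded through C3 to C8 of unit 2 = (2S)-5-(benzyloxy)-2-[4-(benzyloxy)phenyl]-7-(triisopropylsilyloxy)chroman-4-one | O=C1C[C@@H](c2ccc(OCc3ccccc3)cc2)Oc2c1c(OCc3ccccc3)cc(O[Si](C(C)C)(C(C)C)C(C)C)c2[C@H]1C(=O)c2c(OCc3ccccc3)cc(OCc3ccccc3)cc2O[C@H]1c1ccc(OCc2ccccc2)c(OCc2ccccc2)c1 | intermediate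
18 | as 17 with a free 7-OH in unit 2 | O=C1C[C@@H](c2ccc(OCc3ccccc3)cc2)Oc2c1c(OCc3ccccc3)cc(O)c2[C@H]1C(=O)c2c(OCc3ccccc3)cc(OCc3ccccc3)cc2O[C@H]1c1ccc(OCc2ccccc2)c(OCc2ccccc2)c1 | intermediate
19 | (2R,3R)-2-(3,4-dihydroxyphenyl)-5,7-dihydroxy-3-[(2S)-5,7-dihydroxy-2-(4-hydroxyphenyl)-4-oxochroman-8-yl]chroman-4-one | O=C1C[C@@H](c2ccc(O)cc2)Oc2c1c(O)cc(O)c2[C@H]1C(=O)c2c(O)cc(O)cc2O[C@H]1c1ccc(O)c(O)c1 | target

**Step count**

Total: 13 steps. Longest linear sequence: 11 steps (steps 1–6, then 9–13); steps 7 and 8 form the ring A branch.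

**Steps most likely to fail**

Step 11. The carbenoid may be diverted by the lone pair of the aryl ether oxygen (oxonium ylide, then 1,2-shift of the electron-rich benzyl group to C3), may insert into the plain benzyl ether on O5, or may show poor face and cis/trans control. The fallback drops the carbene and closes the same C2–C3 bond with reversed polarity. It sets out from 15: KN(SiMe3)2 (1 equiv, THF, −78 °C), which should remove the more acidic proton between ring D and the ketone, and Ac2O should give the (Z)-enol acetate F1. DDQ with 2,6-dichloropyridine and 4 Å MS in 1,2-dichloroethane should then abstract hydride from the O–CH2–ring B ether only, because plain benzyl ethers resist DDQ. The enol acetate should capture the resulting oxocarbenium ion in a six-membered closure (oxidative C–H cleavage and cyclisation, known for electron-rich benzyl ethers with enol acetates). No catalyst controls the new centres here, but the unit 1 stereoisomers are diastereomers because of C2 of unit 2, so the cis-(2R,3R) isomer is separated by chromatography and the route is rejoined at 17.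

Step 9. Transmetalation of the doubly ortho-substituted arylzinc may be slow, leaving the acid chloride to decompose (ketene formation, or acylative loss of the neighbouring silyl ether with lactonisation). The fallback replaces acylation by addition and oxidation. It sets out from aldehyde 6 and the aryllithium 13 made from 11: ClTi(OiPr)3 converts 13 at −78 °C into the aryltitanium triisopropoxide F2, a non-basic reagent that should add to the aldehyde and not to the flavanone ketone, giving the secondary alcohol F3 as a mixture of carbinol epimers. Dess–Martin periodinane buffered with NaHCO3 oxidises F3 and the route is rejoined at 15.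

Step 7. Bromination may take place para to the hydroxyl group, between the two benzyloxy groups, or twice, and the isomers may be hard to separate. The fallback lets the phenol oxygen fix the position through an oxygen-to-carbon acyl shift and joins ring A to unit 2 without an aryl halide. It sets out from acid 7 and phenol 8: EDC·HCl and catalytic DMAP in CH2Cl2 should give the 3,5-bis(benzyloxy)phenyl ester F4. Sc(OTf)3 (10 mol %) in toluene/MeNO2 at 50 °C should then bring about the Fries rearrangement to the chelated ortho-hydroxy ketone F5, the para position being hindered by the two benzyloxy groups. Mitsunobu etherification of the chelated phenol with purchased 3,4-bis(benzyloxy)benzyl alcohol (PPh3, DIAD, THF) installs the ring B benzyl group without base, and the route is rejoined at 15.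

**Further compounds**

F1 | step 11 | (Z)-enol acetate of 15, acetate on the ring A side carbon of the C=C bond to ring D | O=C1C[C@@H](c2ccc(OCc3ccccc3)cc2)Oc2c1c(OCc3ccccc3)cc(O[Si](C(C)C)(C(C)C)C(C)C)c2/C=C(\OC(C)=O)c1c(OCc2ccccc2)cc(OCc2ccccc2)cc1OCc1ccc(OCc2ccccc2)c(OCc2ccccc2)c1
F2 | step 9 | {2,4-bis(benzyloxy)-6-[3,4-bis(benzyloxy)benzyloxy]phenyl}titanium triisopropoxide | CC(C)O[Ti](OC(C)C)(OC(C)C)c1c(OCc2ccccc2)cc(OCc2ccccc2)cc1OCc1ccc(OCc2ccccc2)c(OCc2ccccc2)c1
F3 | step 9 | secondary alcohol corresponding to 15 (CH(OH) in place of the ketone, both carbinol epimers) | O=C1C[C@@H](c2ccc(OCc3ccccc3)cc2)Oc2c1c(OCc3ccccc3)cc(O[Si](C(C)C)(C(C)C)C(C)C)c2CC(O)c1c(OCc2ccccc2)cc(OCc2ccccc2)cc1OCc1ccc(OCc2ccccc2)c(OCc2ccccc2)c1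
F4 | step 7 | 3,5-bis(benzyloxy)phenyl 2-{(2S)-5-(benzyloxy)-2-[4-(benzyloxy)phenyl]-4-oxo-7-(triisopropylsilyloxy)chroman-8-yl}acetate | O=C1C[C@@H](c2ccc(OCc3ccccc3)cc2)Oc2c1c(OCc3ccccc3)cc(O[Si](C(C)C)(C(C)C)C(C)C)c2CC(=O)Oc1cc(OCc2ccccc2)cc(OCc2ccccc2)c1
F5 | step 7 | ortho-hydroxy ketone: as 15 with a free hydroxyl group in place of the 3,4-bis(benzyloxy)benzyl ether on ring A | O=C1C[C@@H](c2ccc(OCc3ccccc3)cc2)Oc2c1c(OCc3ccccc3)cc(O[Si](C(C)C)(C(C)C)C(C)C)c2CC(=O)c1c(O)cc(OCc2ccccc2)cc1OCc1ccccc1
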